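## Retrosynthetic overview

- **Locants (guaiane type):** C1 = C(OH)(crotonoyl); C2–C4 and C15 = crotonoyl chain; C5 = CH–O-isovaleryl; C6 = CH–O(lactone); C7 = ring-fusion CH; C8 = CH2; C9 = CHOH; C10 = CH(CH3), methyl = C14; C11 = lactone α-carbon, C12 = lactone C=O, C13 = exocyclic CH2.
- **Endgame:** 9-OH and the 5-O-acyl group go back to C9 and C5 ketones. The tertiary 1-OH directs hydride to both. C9 stays masked as a silyl enol ether until C5 is reduced and acylated.
- **Key disconnection:** C6–C7 and C10–C1 are cut together in a catalytic asymmetric intramolecular (4+3) cycloaddition. The γ-lactone ring and the cycloheptane ring therefore form in the same operation, from an achiral open-chain bis(silyl enol ether) that is an isomer of its product.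
- **Enabling feature:** in the cycloheptane ring (C1, C5–C10) oxygen sits on C5, the middle of the arc C6–C5–C1 (siloxyallyl unit), and on C9, the second atom of the arc C10–C9–C8–C7 (dienolsilane). Carbinol C1 adjoins the exocyclic C2 ketone (a latent chelating 1,2-diketone), and the lactone atoms O–C12–C11 span C6 and C7 as a three-atom tether.
- **Precursor:** a vicinal triketone ester, built from a dienone acid (Heck reaction) and a chloro diazo diketone (Claisen-type acylation, diazo transfer) by carboxylate alkylation and oxidation of the diazo carbon.

Key step: step 8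

Assumption 1: the sense of induction is taken from the square-planar chelate model for pyruvate esters, in which the (S,S)-tert-butyl bis(oxazoline) ligand leaves the Si face of the bound ketone open; the (R,R)-ligand is therefore chosen to open the Re face of C1=O.

Assumption 2: 11 is drawn as the triketone, although it should be handled as a mixture with its C5 enol and its C1 hydrate.

## Route

Step 1
Reactants: 1 tert-butyl 2-bromoacrylate; 2 pent-1-en-3-one (ethyl vinyl ketone)
Product: 3 tert-butyl (E)-2-methylidene-5-oxohept-3-enoate
Conditions: Pd(OAc)2 (5 mol %), Bu4NCl, NaHCO3, BHT, DMF, 40 °C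
Reagents that add atoms: none
Why: Heck vinylation under phase-transfer conditions, in which zerovalent palladium formed in the flask inserts into the activated C–Br bond of 1, the vinylpalladium species adds to the unsubstituted terminus of 2, and syn β-hydride elimination should give the E alkene (C7=C8).

Step 2
Reactants: 3 tert-butyl (E)-2-methylidene-5-oxohept-3-enoate
Product: 4 (E)-2-methylidene-5-oxohept-3-enoic acid
Conditions: TFA, CH2Cl2, 0 °C to rt
Reagents that add atoms: none
Why: Acidolysis of the tert-butyl ester (E1 loss of isobutene) should free the acid without touching the dienone, to which hydroxide would add in Michael fashion.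

Step 3
Reactants: 5 (E)-pent-3-en-2-one; 6 2-chloro-N-methoxy-N-methylacetamide
Product: 8 (E)-1-chlorohept-5-ene-2,4-dione, via lithium dienolate 7 (not isolated)
Conditions: LDA, THF, −78 °C; 6, −78 to −40 °C; 1 M HCl
Reagents that add atoms: none
Why: Crossed Claisen-type acylation, in which LDA removes the methyl proton of 5 under kinetic control and the chelated tetrahedral adduct of the N-methoxy-N-methylamide should survive until the acid quench, which prevents double addition, proton exchange with the product and displacement of chloride.

Step 4
Reactants: 8 (E)-1-chlorohept-5-ene-2,4-dione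
Product: 9 (E)-1-chloro-3-diazohept-5-ene-2,4-dione
Conditions: 4-AcNHC6H4SO2N3, Et3N, MeCN, 0 °C
Reagents that add atoms: 4-acetamidobenzenesulfonyl azide, CC(=O)Nc1ccc(cc1)S(=O)(=O)N=[N+]=[N-]
Why: Regitz diazo transfer to the activated C1 methylene, which also removes the acidic protons that would let the γ-chloro diketone close to a 3(2H)-furanone under the basic conditions of the next step.

Step 5
Reactants: 4 (E)-2-methylidene-5-oxohept-3-enoic acid; 9 (E)-1-chloro-3-diazohept-5-ene-2,4-dione
Product: 10 (E)-3-diazo-2,4-dioxohept-5-en-1-yl (E)-2-methylidene-5-oxohept-3-enoate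
Conditions: KHCO3, NaI (10 mol %), DMF, rt
Reagents that add atoms: none
Why: SN2 displacement at the α-chloro ketone (iodide-catalysed, Finkelstein activation) by the potassium carboxylate of 4 forms the O6–C12 ester that later serves as the tether, and the weak base should leave the diazo diketone and both enones untouched.

Step 6
Reactants: 10 (E)-3-diazo-2,4-dioxohept-5-en-1-yl (E)-2-methylidene-5-oxohept-3-enoate
Product: 11 (E)-2,3,4-trioxohept-5-en-1-yl (E)-2-methylidene-5-oxohept-3-enoate
Conditions: dimethyldioxirane (dried acetone solution), CH2Cl2, 4 Å MS, 0 °C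
Reagents that add atoms: dimethyldioxirane, CC1(C)OO1
Why: Oxygen-atom transfer from dimethyldioxirane to a 2-diazo-1,3-dicarbonyl compound gives the vicinal tricarbonyl compound with loss of N2, and the acceptor-substituted C=C bonds of 10 should be epoxidised far more slowly than the diazo carbon is oxidised.

Step 7
Reactants: 11 (E)-2,3,4-trioxohept-5-en-1-yl (E)-2-methylidene-5-oxohept-3-enoate
Product: 13 (1Z,5E)-3,4-dioxo-2-(trimethylsilyloxy)hepta-1,5-dien-1-yl (3E,5Z)-2-methylidene-5-(triisopropylsilyloxy)hepta-3,5-dienoate, via mono-TMS enol ether 12 (not isolated)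
Conditions: TMSCl, Et3N, CH2Cl2, 0 °C; then TIPSOTf, Et3N, −78 to −20 °C; pentane, filtration under argon
Reagents that add atoms: chlorotrimethylsilane, C[Si](C)(C)Cl; triisopropylsilyl triflate, CC(C)[Si](C(C)C)(C(C)C)OS(=O)(=O)C(F)(F)F
Why: Two soft enolisation and O-silylation events, in which TMSCl and Et3N trap the strongly acidic C5 enol of the triketone as the Z enol ether (O5 and O6 cis, C1 acyl group trans to O6), TIPSOTf and Et3N then turn the ethyl enone into the cross-conjugated Z dienolsilane (C14 turned away from the C7=C8 vinyl group to avoid A1,3 strain), and the excess of amine keeps the silyl triflate from acting as a Lewis acid on the diketone.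

Step 8
Reactants: 13 (1Z,5E)-3,4-dioxo-2-(trimethylsilyloxy)hepta-1,5-dien-1-yl (3E,5Z)-2-methylidene-5-(triisopropylsilyloxy)hepta-3,5-dienoate
Product: 15 (4+3) adduct bearing free 1-OH (C5 ketone; 9-OTIPS enol ether; O1/O6/C11/C14 all cis), via O1-trimethylsilyl cycloadduct 14 (not isolated)
Conditions: Cu(OTf)2 (10 mol %), (R,R)-t-Bu-box [2,2'-(propane-2,2-diyl)bis((4R)-4-tert-butyl-4,5-dihydrooxazole)] (11 mol %), CH2Cl2 (2 mM, slow addition of 13), −78 to −20 °C; then AcOH–THF–H2O, 0 °C
Reagents that add atoms: none
Why: Proposed new method: divalent copper should bind the C1/C2 1,2-diketone of 13 as a square-planar five-membered chelate, C10 of the dienolsilane adds to the open Re face of C1=O, the O9-silylated enone cation so formed is captured at C7 by C6 of the TMS enol ether, and TMS then moves from O5 to O1 and releases the catalyst, so that 13 isomerises to 14 in one asynchronous (4+3) event (the acid work-up only frees 1-OH). The closest known reaction types are the Lewis acid-promoted (4+3) cycloaddition of 2-silyloxy enals with dienes, the catalytic asymmetric (4+3) cycloaddition of dienolsilanes with stabilised allyl-type cations, and the copper bis(oxazoline)-catalysed Mukaiyama aldol addition to pyruvates and 1,2-diketones, whose syn preference matches the C1/C10 relationship needed here. The cycloheptene ring closes by the (4+3) mode (aldol bond C10–C1, then 7-endo-trig Michael bond C6–C7), and the same C6–C7 bond closes the γ-lactone ring 5-exo-trig through the O6–C12–C11 tether. C1 is controlled by the ligand, C10 by the Z dienolsilane and C7 by the E C7=C8 bond (C14 and C11 both point outward and end up cis), C6 by the Z enol ester within the W-shaped siloxyallyl unit (O6 and O1 end up cis), and the compact transition state, in which O5 lies over the diene, should place O1, O6, C11 and C14 on one face. The step needs C6–C7 closure rather than (3+2) closure at C9, oxa-Michael closure by O1, attack of C10 at C6, C2 or C4, or intermolecular aldol addition: the short tether with its E double bond cannot span C6 and C9 or bring C10 to C6 without a trans-cycloalkene of seven or eight members, C2 and C4 lie outside the reach of a ring of ten atoms, copper-bound O1 is a poorer and reversible nucleophile, and high dilution suppresses bimolecular paths.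

Step 9
Reactants: 15 (4+3) adduct bearing free 1-OH
Product: 16 5-alcohol (5-OH on the face opposite to O1 and O6; 9-OTIPS enol ether kept)
Conditions: Me4NBH(OAc)3 (1.5 equiv), MeCN–AcOH, −40 °C
Reagents that add atoms: none
Why: Hydroxyl-directed triacetoxyborohydride reduction (Saksena–Evans type), in which exchange at the free 1-OH gives an alkoxyborohydride that delivers hydride to the face of C5=O syn to O1 and so sets 5-OH trans to O1 and O6, while the α-acyloxy ketone is more electrophilic than the conjugated C2 enone and C9 is masked.

Step 10
Reactants: 16 5-alcohol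
Product: 17 5-O-isovalerate (9-OTIPS enol ether, free 1-OH)
Conditions: (Me2CHCH2CO)2O, DMAP (cat.), pyridine, CH2Cl2, 0 °C to rt
Reagents that add atoms: isovaleric anhydride, CC(C)CC(=O)OC(=O)CC(C)C
Why: DMAP-catalysed acylation should take the secondary 5-OH only, because the tertiary 1-OH is flanked by four substituted carbons and no other free hydroxyl group is present at this stage.

Step 11
Reactants: 17 5-O-isovalerate
Product: 18 9-ketone (5-O-isovalerate, free 1-OH)
Conditions: HF·pyridine, pyridine, THF, 0 °C
Reagents that add atoms: none
Why: Fluoride-assisted protodesilylation of the silyl enol ether, in which protonation at C8 creates no stereocentre and the weakly acidic medium should avoid retro-aldol cleavage of C1–C10 and epimerisation at C10.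

Step 12
Reactants: 18 9-ketone
Product: 19 CNP0186412.1 (target)
Conditions: Me4NBH(OAc)3 (3 equiv), MeCN–AcOH, −30 °C
Reagents that add atoms: none
Why: Saksena–Evans anti reduction of a β-hydroxy ketone, in which the borohydride bound to 1-OH delivers hydride to the face of C9=O syn to O1 and so sets 9-OH anti to 1-OH and trans to C14, the saturated ketone being reduced faster than the conjugated C2 ketone.

## Compound list

In 14 to 18 the absolute configuration at the centres already set is that of 19.

1 | tert-butyl 2-bromoacrylate | C=C(Br)C(=O)OC(C)(C)C | starting material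
2 | pent-1-en-3-one (ethyl vinyl ketone) | C=CC(=O)CC | starting material
3 | tert-butyl (E)-2-methylidene-5-oxohept-3-enoate | C=C(/C=C/C(=O)CC)C(=O)OC(C)(C)C | intermediate
4 | (E)-2-methylidene-5-oxohept-3-enoic acid | C=C(/C=C/C(=O)CC)C(=O)O | intermediate
5 | (E)-pent-3-en-2-one | C/C=C/C(C)=O | starting material
6 | 2-chloro-N-methoxy-N-methylacetamide | CON(C)C(=O)CCl | starting material
7 | lithium (E)-penta-1,3-dien-2-olate | [Li+].[O-]C(=C)/C=C/C | intermediate
8 | (E)-1-chlorohept-5-ene-2,4-dione | C/C=C/C(=O)CC(=O)CCl | intermediate
9 | (E)-1-chloro-3-diazohept-5-ene-2,4-dione | C/C=C/C(=O)C(=[N+]=[N-])C(=O)CCl | intermediate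
10 | (E)-3-diazo-2,4-dioxohept-5-en-1-yl (E)-2-methylidene-5-oxohept-3-enoate | C/C=C/C(=O)C(=[N+]=[N-])C(=O)COC(=O)C(=C)/C=C/C(=O)CC | intermediate
11 | (E)-2,3,4-trioxohept-5-en-1-yl (E)-2-methylidene-5-oxohept-3-enoate | C/C=C/C(=O)C(=O)C(=O)COC(=O)C(=C)/C=C/C(=O)CC | intermediate
12 | (1Z,5E)-3,4-dioxo-2-(trimethylsilyloxy)hepta-1,5-dien-1-yl (E)-2-methylidene-5-oxohept-3-enoate | C/C=C/C(=O)C(=O)/C(O[Si](C)(C)C)=C/OC(=O)C(=C)/C=C/C(=O)CC | intermediate
13 | (1Z,5E)-3,4-dioxo-2-(trimethylsilyloxy)hepta-1,5-dien-1-yl (3E,5Z)-2-methylidene-5-(triisopropylsilyloxy)hepta-3,5-dienoate | C/C=C/C(=O)C(=O)/C(O[Si](C)(C)C)=C/OC(=O)C(=C)/C=C/C(O[Si](C(C)C)(C(C)C)C(C)C)=C/C | intermediate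
14 | O1-trimethylsilyl cycloadduct: cis-fused α-methylene-γ-lactone (O on C6, C11 on C7) on a cyclohept-8-ene ring; C5 ketone; C1 bears OTMS and (E)-but-2-enoyl; C9 bears OTIPS; C10 bears CH3; O1, O6, C11 and C14 on one face | C=C1C(=O)O[C@@H]2[C@H]1C=C(O[Si](C(C)C)(C(C)C)C(C)C)[C@H](C)[C@@](O[Si](C)(C)C)(C(=O)/C=C/C)C2=O | intermediate
15 | as 14, with free 1-OH | C=C1C(=O)O[C@@H]2[C@H]1C=C(O[Si](C(C)C)(C(C)C)C(C)C)[C@H](C)[C@@](O)(C(=O)/C=C/C)C2=O | intermediate
16 | as 15, with C5 as CHOH; 5-OH on the face opposite to O1 and O6 | C=C1C(=O)O[C@@H]2[C@H]1C=C(O[Si](C(C)C)(C(C)C)C(C)C)[C@H](C)[C@@](O)(C(=O)/C=C/C)[C@H]2O | intermediate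
17 | as 16, with 5-O-(3-methylbutanoyl) | C=C1C(=O)O[C@@H]2[C@H]1C=C(O[Si](C(C)C)(C(C)C)C(C)C)[C@H](C)[C@@](O)(C(=O)/C=C/C)[C@H]2OC(=O)CC(C)C | intermediate
18 | as 17, with C9 ketone and C8 as CH2 | C=C1C(=O)O[C@@H]2[C@H]1CC(=O)[C@H](C)[C@@](O)(C(=O)/C=C/C)[C@H]2OC(=O)CC(C)C | intermediate
19 | (3aS,5R,6S,7S,8S,8aR)-7-[(E)-but-2-enoyl]-5,7-dihydroxy-6-methyl-3-methylidene-2-oxooctahydro-2H-cyclohepta[b]furan-8-yl 3-methylbutanoate (CNP0186412.1; guaiane-type locants 1S,5S,6R,7S,9R,10S) | C=C1C(=O)O[C@@H]2[C@H]1C[C@@H](O)[C@H](C)[C@@](O)(C(=O)/C=C/C)[C@H]2OC(=O)CC(C)C | target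

## Step count

- Total step count: 12.
- Longest linear sequence: 10 steps (steps 3 to 12 from 5; equally steps 1, 2 and 5 to 12 from 1).

## Steps most likely to fail

**Step 8.**
- *What may go wrong:* the bulky dienolsilane may add too slowly to the chelated diketone. Intermolecular aldol addition, ring closure through O1, or loss of the silyl groups could then overtake the second C–C bond formation. The compact and extended transition states may also be poorly discriminated.
- *Fallback:* it sets out from 13 and comes back at 15. It uses the known two-stage equivalent of a (4+3) cycloaddition of 2-silyloxy carbonyl compounds, a Diels–Alder reaction followed by α-ketol-type ring expansion.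
- *Cycloaddition:* 13 is heated in dilute toluene (BHT, 130 °C). The C5=C6 double bond, activated by the C1 acyl group, adds across C7 and C10 of the dienolsilane in the orientation fixed by the tether. This gives the cis-fused lactone-cyclohexene Diels–Alder adduct F1, in which C5 is quaternary (OTMS and the C1 acyl group).
- *Ring expansion:* Me2AlCl in CH2Cl2 at −78 °C then bridges O5 and O1 and induces the 1,2-shift of C10 from C5 to C1. C10 migrates with retention, on the face of C1=O fixed by the chelate. This enlarges the six-membered ring to 14, and AcOH–THF–H2O gives 15.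
- *Enantiopurity:* the thermal cycloaddition is not enantioselective, so 15 would be separated from its mirror image by preparative chromatography on a chiral phase.

**Step 6.**
- *What may go wrong:* epoxidation of the diene may compete with oxidation of the diazo carbon. The triketone may also hydrate and suffer C–C cleavage during oxidation and concentration.
- *Fallback:* it sets out from 10 and comes back at 11, and replaces oxygen-atom transfer by insertion and alcohol oxidation.
- *Sequence:* Rh2(OAc)4 (1 mol %) in wet CH2Cl2 converts 10 by O–H insertion of the rhodium carbenoid into water to the 3-hydroxy-2,4-diketone ester F2. Dess–Martin periodinane buffered with pyridine then oxidises the carbinol to 11 under anhydrous conditions.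

**Step 9.**
- *What may go wrong:* the hindered 1-OH, flanked by two carbonyl groups, may exchange slowly with the borohydride. Discrimination between the C5 ketone and the C2 enone, both next to 1-OH, may also be poor.
- *Fallback:* it sets out from 15 and comes back at 16, and gives up selective reduction for exhaustive reduction and selective re-oxidation.
- *Sequence:* an excess of Me4NBH(OAc)3 at 0 °C reduces both carbonyl groups under direction by 1-OH to the 1,2,5-triol F3 (epimers at C2). MnO2 in CH2Cl2 then oxidises only the allylic C2 carbinol back to the enone and leaves the saturated 5-OH untouched.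

## Further compounds

F1 | step 8 | Diels–Alder adduct (racemic; the enantiomer that leads to 15 is drawn): cis-fused α-methylene-γ-lactone on a cyclohexene ring made of C5, C6, C7, C8, C9 and C10; C5 bears OTMS and the (E)-2-oxopent-3-enoyl group; C9 bears OTIPS; O5, O6, C11 and C14 on one face | C=C1C(=O)O[C@@H]2[C@H]1C=C(O[Si](C(C)C)(C(C)C)C(C)C)[C@H](C)[C@@]2(O[Si](C)(C)C)C(=O)C(=O)/C=C/C
F2 | step 6 | (E)-3-hydroxy-2,4-dioxohept-5-en-1-yl (E)-2-methylidene-5-oxohept-3-enoate (carbinol centre racemic, lost on oxidation) | C/C=C/C(=O)C(O)C(=O)COC(=O)C(=C)/C=C/C(=O)CC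
F3 | step 9 | 1,2,5-triol: as 16, with the C2 ketone reduced to the allylic alcohol (mixture of C2 epimers, centre left open) | C=C1C(=O)O[C@@H]2[C@H]1C=C(O[Si](C(C)C)(C(C)C)C(C)C)[C@H](C)[C@@](O)(C(O)/C=C/C)[C@H]2O
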